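**Remarks on the chemistry.** Flavone numbering is used throughout (O1, C2, C3, C4, C4a, C5–C8, C8a; ring B C1'–C6'; bridge C9, C10, C11, O12). The structures of the target, of the key-step precursor and of the key-step product were checked atom by atom and are consistent. One point of bookkeeping is corrected: the new bond C2–C3 raises the ring count by one only, since rings C and D replace the twelve-membered ring, which survives as their common perimeter (6 + 8 − 2 = 12). The O4' protecting group is chosen as benzyl. Aldehyde 6 is treated as not in stock; it is a catalogue compound, and buying it would save step 3.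

## Structural features

Cyclointegrin is a 5-hydroxy-7-methoxyflavone (rings A, C and B) in which C3 of the pyranone and C2' of ring B are bridged by C9H2–C10H2–C11(CH3)2–O12, so that an eight-membered ether ring D (C2, C3, C9, C10, C11, O12, C2', C1') is fused to ring C along C2–C3 and to ring B along C1'–C2'. Ring A is a phloroglucinol unit with the acyl carbon C4 between two oxygens (O1 and the chelated 5-OH) and para to the 7-methoxy group; ring B carries the free 4'-OH para to C1'. The molecule has no stereocentre, so no stereocentres stand next to each other and the problem is one of ring construction and regiochemistry. The fragile points are the tertiary alkyl aryl ether O12–C11, which ionises under strong protic or Lewis acid and cannot be made by displacement at carbon, the electron-rich ring A, and the free phenols. The real difficulty is ring D, a medium ring that contains the fully substituted C2=C3 bond and the twisted C2–C1' bond, for which direct closure is disfavoured. The key step exploits the fact that C2–C3 is the one bond common to rings C and D: without it the two rings merge into a single twelve-membered ring (O1, C2, C1', C2', O12, C11, C10, C9, C3, C4, C4a, C8a) holding an aryl ester (O1–C2) and an aryl ketone (C4) whose only α-carbon is C3, with C3 and C2 kept 1,5 to each other through C4–C4a–C8a–O1. Because ring A without its ester has two equivalent hydroxy groups flanking the acyl group, the macrocycle can be closed onto either oxygen and the other becomes 5-OH.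

## Logic of the disconnections

18 ⇒ 17. Only the O4'–CH2Ph bond is cut. The 4'-oxygen must be masked from step 4 to step 9, because a free 4'-phenoxide para to C2 would turn the lactone carbonyl into a vinylogous carboxylate and stop the acyl transfer. There is no skeletal gain, but the last step becomes neutral. The demand is a hydrogenolysis that leaves C2=C3, C4=O and the O12–C11 ether alone. Benzyl is preferred to a silyl group because the group must survive an alkoxide with release of fluoride, an aryllithium and a lithium amide.

17 ⇒ 14 (through 16 and 15). Bond C2–C3 is cut, after formal rehydration of C2=C3. This is the only cut that opens rings C and D at once, and it turns a medium ring into a large one: 14 is simply the aryl ester of an ortho-hydroxyaryl ketone. The forward step must make the C3 enolate add to C2 across the ring and not between molecules, must use a base that does not open the lactone, and must dehydrate 16 with acid weak enough to spare O12–C11.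

14 ⇒ 12. The ester bond O1–C2 is cut. It is the natural last bond of a lactone, and the symmetry of ring A in 12 means that no phenol has to be differentiated. The gain is an open-chain precursor. The forward step needs high dilution and an activation of the carboxyl group (13) that acylates a hydrogen-bonded phenol.

12 ⇒ 11. The two acetal protecting groups on the ring A oxygens are put back. Ring A needs groups that direct the metalation in the step before and that come off without hydrogenolysis, since the O4' benzyl ether must stay. The demand is an acid hydrolysis dilute enough to leave the tertiary ether intact.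

11 ⇒ 2 + 9 (through 10). Bond C4–C4a is cut. This places the acyl carbon between the two ring A oxygens and para to the methoxy group, a regiochemistry that electrophilic acylation of 1 would not give cleanly. The cut separates ring A from the rest of the molecule. The forward step needs lithiation of 2 at the carbon between the two acetal oxygens, a single addition to the acyl donor, and tolerance of the carboxyl group, which rides along as its lithium salt.

9 ⇒ 8. The C2 carboxyl group is traced back to a formyl group. The formyl group activates the ring for the ether formation and, unlike an ester, cannot hand over an alkoxide that would compete as a nucleophile. The demand is an oxidation that spares the electron-rich arene and the amide.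

8 ⇒ 4 + 6 (through 7). Bond O12–C2' is cut. The tertiary carbon C11 rules out displacement at carbon, so the polarity is reversed: the tertiary alkoxide is the nucleophile and the arene the electrophile. The bond is made early, between the two simplest partners and before any enolisable ketone exists. The forward step needs the hindered alkoxide to attack the ring carbon and the amide to tolerate the base.

4 ⇒ 3, 6 ⇒ 5, 2 ⇒ 1. The amide C–N bond, the benzyl ether and the two acetal ethers are cut. Each leads to a commercial compound in one step and asks only for standard acyl substitution and O-alkylation.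

## Other disconnections considered

Alternative 1: The cut removes C4–C3 and O1–C2 of ring C and leads to the salicylaldehyde A2 (formyl carbon = C4) and the aryl alkyl alkyne A3. In the forward step [Cp*RhCl2]2 with Cu(OAc)2 as oxidant would activate the aldehyde C–H bond next to the phenoxide on trivalent rhodium, insert the alkyne with the aryl-bearing carbon next to the metal, and close ring C by C–O reductive elimination to give A1.
- In its favour: it is convergent, both partners are short to make, no strong base is used, and ring A regiochemistry is already fixed in A2. Up to A1 it is probably the better of the two plans in step count.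
- Against it here: the ortho-fluorine twists the aryl group of A3 and may erode the aryl/alkyl bias that decides the insertion sense, and a free tertiary alcohol must pass hot oxidising conditions. Above all, ring D is still open in A1. It would have to be closed as an eight-membered ring by the tertiary alkoxide displacing fluoride at C2', activated only through the vinylogous carbonyl. The same alkoxide can reach C2 of the pyranone through a six-membered array, and conjugate addition with ring C opening looks easier.
- Comparison: on structure, the alternative builds ring C elegantly but leaves the hard ring to the weakest step, whereas the chosen plan lets ring D fall out of the same bond formation that closes ring C. On mechanism, both rest on known reaction types. The two are equal in having no stereochemical issue and in ending with a hydrogenolysis. On step economy the alternative is better only if the last closure works.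

Alternative 2: The cut removes C9–C10 and C2–C3 and restores a C2–C10 bond, leading to the chromanone enamine A5 and the ring A ynone A6. In the forward step the enamine β-carbon (C10) would add to the terminal alkyne carbon (C9), the aminocyclobutene would form with bond C2–C3, and its opening at C2–C10 would give the eight-membered enaminone A4.
- In its favour: ring D arises by two-carbon ring expansion of a six-membered ring, so neither a medium-ring cyclisation nor a macrocyclisation is needed. The tertiary ether O12–C11 comes ready-made from a condensation of an ortho-hydroxyaryl methyl ketone with a simple ketone; on this bond the alternative is the better plan, because it avoids substitution by a tertiary alkoxide altogether. Ring C would then close easily by addition–elimination of a ring A phenol at C2 with loss of the amine. The step count should be equal or lower.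
- Against it here: the enamine A5 sits next to a quaternary carbon and derives from an electron-rich, poorly electrophilic ketone. A terminal ynone such as A6 can stop at the open-chain Michael adduct or be attacked by liberated amine. Exactly one of the two benzyl ethers of ring A must be removed before ring C can close, and C9=C10 must later be saturated without touching C2=C3.
- Comparison: on structure, both plans make C2–C3 the strategic bond. On mechanism, the alternative has more competing pathways in its key step than an acyl transfer through the ordinary six-membered array. On step economy it is at least equal.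

Alternative 3: The cut removes C4a–C8a and O1–C2 and leads to the pyranone-masked polyketone A8, in which ring D is already present as a β-methoxy enone. In the forward step Mg(OMe)2 in methanol would open the pyranone, the C4a methylene would attack the freed C8a ester (Claisen condensation, aromatisation of ring A), and the new C8a phenoxide would add to C2 and expel methoxide to give A7, which is the same compound as 17.
- In its favour: the oxygen pattern of ring A is programmed by the pyranone methoxy group, so no directed metalation and no ring A regiochemistry problem arise; on this point it is equal or better. Rings A and C form in one mild operation, and the endgame is identical (equal).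
- Against it here: A8 must already contain the eight-membered ring with the C2(OMe)=C3 unit and the acyl side chain, so the main difficulty of the target is moved into the precursor unsolved. The unmasked keto ester can fold in other ways (aldol instead of Claisen closure, or return to the pyranone), and methoxide can add at C2 before ring A exists. The linear sequence would be clearly longer.
- Comparison: on structure, the alternative is strong for ring A and silent on ring D. On mechanism, it depends on the folding selectivity of a polyketone, whereas the chosen plan has a single enolisable carbon and a single ester. On step economy the chosen plan is better.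

Key step: step 9

## Route

Step 1
Reactants: 1 5-methoxyresorcinol
Product: 2 1-methoxy-3,5-bis(methoxymethoxy)benzene
Conditions: MOMCl, K2CO3, acetone, 0 °C → rt
Reagents that add atoms: chloromethyl methyl ether, COCCl
Why: Williamson-type O-alkylation of the two equivalent phenols. The methoxymethyl ethers are chosen because together they direct the lithiation of step 6 to the carbon between them and leave in dilute aqueous acid in step 7.

Step 2
Reactants: 3 6,6-dimethyltetrahydro-2H-pyran-2-one
Product: 4 5-hydroxy-N-methoxy-N,5-dimethylhexanamide
Conditions: MeNH(OMe)·HCl, i-PrMgCl, THF, −20 → 0 °C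
Reagents that add atoms: N,O-dimethylhydroxylamine hydrochloride, CNOC.Cl
Why: Aminolysis of the lactone by the magnesium amide (Weinreb amide formation); the tertiary magnesium alkoxide does not re-close, and a neutral work-up keeps the hydroxy amide from relactonising.

Step 3
Reactants: 5 2-fluoro-4-hydroxybenzaldehyde
Product: 6 4-(benzyloxy)-2-fluorobenzaldehyde
Conditions: BnBr, K2CO3, DMF, rt
Reagents that add atoms: benzyl bromide, BrCc1ccccc1
Why: Williamson ether synthesis on the acidic para-formyl phenol; the benzyl ether is inert to every later reagent up to the final hydrogenolysis.

Step 4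
Reactants: 4 5-hydroxy-N-methoxy-N,5-dimethylhexanamide; 6 4-(benzyloxy)-2-fluorobenzaldehyde
Product: 8 5-[5-(benzyloxy)-2-formylphenoxy]-N-methoxy-N,5-dimethylhexanamide, via potassium alkoxide 7 (not isolated)
Conditions: KH (slight deficit relative to 4), THF, 0 °C; then 6, 0 °C → rt
Reagents that add atoms: none
Why: Nucleophilic aromatic substitution by addition–elimination: the pre-formed tertiary alkoxide 7 adds at C2' ortho to the formyl group, which stabilises the Meisenheimer intermediate, and fluoride leaves. The formyl group has no α-hydrogen and, unlike an ester, cannot exchange alkoxide; the benzyloxy group is meta to the reacting carbon; the slight deficit of KH leaves no free base for the amide.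

Step 5
Reactants: 8 5-[5-(benzyloxy)-2-formylphenoxy]-N-methoxy-N,5-dimethylhexanamide
Product: 9 4-(benzyloxy)-2-({6-[methoxy(methyl)amino]-2-methyl-6-oxohexan-2-yl}oxy)benzoic acid
Conditions: NaClO2, NaH2PO4, 2-methylbut-2-ene, t-BuOH/H2O, rt
Reagents that add atoms: sodium chlorite, [Na+].[O-]Cl=O
Why: Pinnick oxidation: chlorous acid adds to the aldehyde and fragments to the acid, and the alkene traps the hypochlorous acid so that the electron-rich ring is not chlorinated. The amide and both ethers are inert in the weakly acidic buffer.

Step 6
Reactants: 2 1-methoxy-3,5-bis(methoxymethoxy)benzene; 9 4-(benzyloxy)-2-({6-[methoxy(methyl)amino]-2-methyl-6-oxohexan-2-yl}oxy)benzoic acid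
Product: 11 4-(benzyloxy)-2-({6-[4-methoxy-2,6-bis(methoxymethoxy)phenyl]-2-methyl-6-oxohexan-2-yl}oxy)benzoic acid, via aryllithium 10 (not isolated)
Conditions: 2 (2.4 equiv), n-BuLi (2.3 equiv), THF, 0 °C; then 9, −78 → 0 °C; aq NH4Cl
Reagents that add atoms: none
Why: Directed ortho-metalation: the two OCH2OCH3 groups chelate lithium and acidify the carbon they share, so 10 forms there and not next to the methoxy group. One equivalent of 10 turns the acid into its inert lithium carboxylate and a second adds to the Weinreb amide, whose chelated tetrahedral adduct releases the ketone only on work-up (Weinreb ketone synthesis), so no second addition occurs.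

Step 7
Reactants: 11 4-(benzyloxy)-2-({6-[4-methoxy-2,6-bis(methoxymethoxy)phenyl]-2-methyl-6-oxohexan-2-yl}oxy)benzoic acid
Product: 12 4-(benzyloxy)-2-{[6-(2,6-dihydroxy-4-methoxyphenyl)-2-methyl-6-oxohexan-2-yl]oxy}benzoic acid
Conditions: 3 M aq HCl, THF, 40 °C
Reagents that add atoms: none
Why: Acid hydrolysis of the two aryl methoxymethyl acetals, helped by the ortho carbonyl group. The tertiary alkyl aryl ether needs strong anhydrous acid to ionise and should survive dilute aqueous acid, as should the benzyl ether; THF is used instead of an alcohol so that the acid is not esterified.

Step 8
Reactants: 12 4-(benzyloxy)-2-{[6-(2,6-dihydroxy-4-methoxyphenyl)-2-methyl-6-oxohexan-2-yl]oxy}benzoic acid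
Product: 14 twelve-membered seco-C2–C3 macrolactone (4'-O-benzyl; free 5-OH), via mixed anhydride 13 (not isolated)
Conditions: 2-methyl-6-nitrobenzoic anhydride, DMAP, CH2Cl2, rt, slow addition of 12 (final 2 mM)
Reagents that add atoms: none
Why: Shiina macrolactonisation: the carboxyl group is activated as the hindered mixed anhydride 13 and DMAP passes the acyl group to a ring A phenol. The two phenols are equivalent by symmetry, so either gives 14 and the other remains as the chelated 5-OH; slow addition favours the twelve-membered ring over oligomers.

Step 9
Reactants: 14 twelve-membered seco-C2–C3 macrolactone (4'-O-benzyl; free 5-OH)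
Product: 17 4'-O-benzylcyclointegrin, via dilithium enolate 15 (not isolated), via 2-hydroxyflavanone hemiketal 16 (not isolated)
Conditions: LiN(SiMe3)2 (3.5 equiv), THF (5 mM), −78 → 0 °C; AcOH; then PPTS, toluene, 60 °C
Reagents that add atoms: none
Why: Baker–Venkataraman rearrangement run in transannular mode: the first equivalent of base makes the chelated 5-phenoxide, the second the C3 enolate 15 (C3 is the only enolisable carbon), and the enolate carbon adds to the lactone carbonyl C2 through the usual six-membered array C3–C4–C4a–C8a–O1–C2. Because the migrating aroyl group is tied to C3 through C9–C10–C11–O12–C2'–C1', the one new bond C2–C3 closes ring C (6-exo-trig) and ring D (8-exo-trig) together, and the twelve-membered ring becomes their common perimeter. The lithium hemiketal either persists or opens at O1–C2 to the enolate of the 1,3-diketone, which still has one acidic hydrogen at C3 and so offers the usual thermodynamic sink; both forms converge on 16 after the acetic acid quench. Pyridinium tosylate then ionises 16 at C2 to an oxocarbenium ion stabilised by O1 and ring B, and loss of H3 gives the aromatic pyranone; the acid is kept weak because the tertiary ether O12–C11 would ionise under strong acid. C2 and C3 of 16 are stereogenic only in passing and both are erased, so nothing needs to be controlled and 17 has no stereocentre. The step needs the addition across the ring to beat acyl transfer between molecules, which the fixed 1,5-distance of C3 and C2 over ring A and the 5 mM concentration should secure, and it needs the base to spare the ester, which a hindered non-nucleophilic amide does. The closest known reaction type is the base-induced O-to-C aroyl shift of 2-aroyloxyaryl ketones followed by acid cyclodehydration to flavones, including 3-alkyl cases.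

Step 10
Reactants: 17 4'-O-benzylcyclointegrin
Product: 18 cyclointegrin
Conditions: H2 (1 atm), 10% Pd/C, EtOAc/MeOH, rt
Reagents that add atoms: none
Why: Hydrogenolysis of the benzyl aryl ether on palladium. The tetrasubstituted C2=C3 bond of the vinylogous ester, the chelated C4 carbonyl and the non-benzylic ether O12–C11 should not be reduced at one atmosphere and room temperature, and neither acid nor fluoride touches ring D.

## Compound list

1 | 5-methoxyresorcinol | COc1cc(O)cc(O)c1 | starting material
2 | 1-methoxy-3,5-bis(methoxymethoxy)benzene | COCOc1cc(OC)cc(OCOC)c1 | intermediate
3 | 6,6-dimethyltetrahydro-2H-pyran-2-one | CC1(C)CCCC(=O)O1 | starting material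
4 | 5-hydroxy-N-methoxy-N,5-dimethylhexanamide | CON(C)C(=O)CCCC(C)(C)O | intermediate
5 | 2-fluoro-4-hydroxybenzaldehyde | O=Cc1ccc(O)cc1F | starting material
6 | 4-(benzyloxy)-2-fluorobenzaldehyde | O=Cc1ccc(OCc2ccccc2)cc1F | intermediate
7 | potassium 6-[methoxy(methyl)amino]-2-methyl-6-oxohexan-2-olate (not isolated) | CON(C)C(=O)CCCC(C)(C)[O-].[K+] | intermediate
8 | 5-[5-(benzyloxy)-2-formylphenoxy]-N-methoxy-N,5-dimethylhexanamide | CON(C)C(=O)CCCC(C)(C)Oc1cc(OCc2ccccc2)ccc1C=O | intermediate
9 | 4-(benzyloxy)-2-({6-[methoxy(methyl)amino]-2-methyl-6-oxohexan-2-yl}oxy)benzoic acid | CON(C)C(=O)CCCC(C)(C)Oc1cc(OCc2ccccc2)ccc1C(=O)O | intermediate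
10 | [4-methoxy-2,6-bis(methoxymethoxy)phenyl]lithium (not isolated) | COCOc1cc(OC)cc(OCOC)c1[Li] | intermediate
11 | 4-(benzyloxy)-2-({6-[4-methoxy-2,6-bis(methoxymethoxy)phenyl]-2-methyl-6-oxohexan-2-yl}oxy)benzoic acid | COCOc1cc(OC)cc(OCOC)c1C(=O)CCCC(C)(C)Oc1cc(OCc2ccccc2)ccc1C(=O)O | intermediate
12 | 4-(benzyloxy)-2-{[6-(2,6-dihydroxy-4-methoxyphenyl)-2-methyl-6-oxohexan-2-yl]oxy}benzoic acid (seco acid) | COc1cc(O)c(C(=O)CCCC(C)(C)Oc2cc(OCc3ccccc3)ccc2C(=O)O)c(O)c1 | intermediate
13 | mixed anhydride of 12 with 2-methyl-6-nitrobenzoic acid (not isolated) | COc1cc(O)c(C(=O)CCCC(C)(C)Oc2cc(OCc3ccccc3)ccc2C(=O)OC(=O)c2c(C)cccc2[N+](=O)[O-])c(O)c1 | intermediate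
14 | twelve-membered seco-C2–C3 macrolactone: the carboxyl group of 12 esterifies one ring A hydroxy group; ring atoms O1, C2(=O), C1', C2', O12, C11(CH3)2, C10H2, C9H2, C3H2, C4(=O), C4a, C8a; 4'-OBn, 5-OH, 7-OMe | COc1cc(O)c2c(c1)OC(=O)c1ccc(OCc3ccccc3)cc1OC(C)(C)CCCC2=O | intermediate
15 | dilithium salt of 14 (5-phenoxide and C3=C4 enolate, enolate geometry not defined; not isolated) | COc1cc([O-])c2c(c1)OC(=O)c1ccc(OCc3ccccc3)cc1OC(C)(C)CCC=C2[O-].[Li+].[Li+] | intermediate
16 | 4'-O-benzyl-2-hydroxy-2,3-dihydrocyclointegrin (2-hydroxyflavanone hemiketal; C2 and C3 transient stereocentres, configuration not controlled, mixture; not isolated) | COc1cc(O)c2c(c1)OC1(O)C(CCC(C)(C)Oc3cc(OCc4ccccc4)ccc31)C2=O | intermediate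
17 | 4'-O-benzylcyclointegrin | COc1cc(O)c2c(=O)c3c(oc2c1)-c1ccc(OCc4ccccc4)cc1OC(C)(C)CC3 | intermediate
18 | cyclointegrin | COc1cc(O)c2c(=O)c3c(oc2c1)-c1ccc(O)cc1OC(C)(C)CC3 | target

## Step count and least certain steps

Total step count: 10 (9 if 6 is bought). Longest linear sequence: 8 steps (3 → 4 → 8 → 9 → 11 → 12 → 14 → 17 → 18; equally long from 5).

**Step 9 (key step).** The most likely failure is that the C3 enolate does not reach C2 from inside the twelve-membered ring, because the ring may hold the lactone carbonyl turned away from the six-membered array; acyl transfer between molecules or slow loss of material would then take over. A second risk is ionisation of the O12–C11 ether if the dehydration is pushed with stronger acid. The fallback sets out from 11 and comes back at 17. Acid 11 would be methylated (MeI, K2CO3, DMF) to methyl ester F1. Its ketone enolate (LiN(SiMe3)2, THF, high dilution; here a monoanion, since ring A is still protected) would undergo an intramolecular Claisen condensation with the benzoate ester and form C2–C3 directly as the eight-membered β-diketone F2. Dilute aqueous HCl in THF would then remove both acetal groups and let the freed phenol close ring C by cyclodehydration to 17.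

**Step 8.** The most likely failure is esterification between molecules (linear and cyclic oligomers) outrunning closure of a twelve-membered ring that must hold two ortho-fused arenes and a twisted aryl ketone; acylation of the phenols by the dehydrating anhydride is a second risk. The fallback sets out from 12 and comes back at 14. The acid would be converted with N,N'-dicyclohexylcarbodiimide and pentafluorophenol (EtOAc, 0 °C, no acyl-transfer catalyst) into pentafluorophenyl ester F3, which is isolated. Slow addition of F3 to Cs2CO3 in MeCN at 50 °C would then close the ring through the caesium phenoxide, with activation and cyclisation separated.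

**Step 4.** The most likely failure is loss of the Weinreb amide to the base (deprotonation next to the amide followed by addition to the formyl group, or elimination across N–OCH3) while the hindered alkoxide attacks slowly ortho to a formyl group weakened by the para benzyloxy group. The fallback sets out from 3 and comes back at 8. The lactone would be opened with one equivalent of aqueous KOH to potassium 5-hydroxy-5-methylhexanoate F4, which is dried and deprotonated at oxygen (KH, THF/DMF); the alkoxide–carboxylate carries no amide. It would be arylated with 6 to 5-[5-(benzyloxy)-2-formylphenoxy]-5-methylhexanoic acid F5. Amidation of the aliphatic acid (1,1'-carbonyldiimidazole, then MeNH(OMe)·HCl) would give 8.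

**Step 7.** The most likely failure is ionisation of the tertiary ether O12–C11 alongside the acetal hydrolysis, which would detach ring B from the chain. The fallback sets out from 1 and comes back at 12, and replaces acid by fluoride. Compound 1 would be protected as bis-SEM ether F6 (2-(trimethylsilyl)ethoxymethyl chloride, K2CO3), lithiated between the two acetal oxygens (n-BuLi, THF, 0 °C) to aryllithium F7, and added to 9 as in step 6 to give bis-SEM keto acid F8. Bu4NF in THF at 50 °C, with ethane-1,2-diamine to take up formaldehyde, would then give 12.

**Step 6.** The most likely failure is proton abstraction instead of addition: the hindered aryllithium 10 may act as a base on the CH2 next to the amide or on N–OCH3, returning the amide or cutting it down. The fallback sets out from 9 and comes back at 11. The Weinreb amide would be reduced (i-Bu2AlH, 2.2 equiv, THF, −78 °C; the first equivalent is taken up by the acid) to aldehyde acid F9. Addition of excess 10 at −78 °C to this better electrophile would give racemic carbinol F10, and Dess–Martin periodinane would oxidise it to 11.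

## Further compounds

F1 | step 9 | methyl 4-(benzyloxy)-2-({6-[4-methoxy-2,6-bis(methoxymethoxy)phenyl]-2-methyl-6-oxohexan-2-yl}oxy)benzoate | COCOc1cc(OC)cc(OCOC)c1C(=O)CCCC(C)(C)Oc1cc(OCc2ccccc2)ccc1C(=O)OC
F2 | step 9 | 9-(benzyloxy)-5-[4-methoxy-2,6-bis(methoxymethoxy)benzoyl]-2,2-dimethyl-3,4-dihydro-2H-1-benzoxocin-6(5H)-one (racemic) | COCOc1cc(OC)cc(OCOC)c1C(=O)C1CCC(C)(C)Oc2cc(OCc3ccccc3)ccc2C1=O
F3 | step 8 | pentafluorophenyl 4-(benzyloxy)-2-{[6-(2,6-dihydroxy-4-methoxyphenyl)-2-methyl-6-oxohexan-2-yl]oxy}benzoate | COc1cc(O)c(C(=O)CCCC(C)(C)Oc2cc(OCc3ccccc3)ccc2C(=O)Oc2c(F)c(F)c(F)c(F)c2F)c(O)c1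
F4 | step 4 | potassium 5-hydroxy-5-methylhexanoate | CC(C)(O)CCCC(=O)[O-].[K+]
F5 | step 4 | 5-[5-(benzyloxy)-2-formylphenoxy]-5-methylhexanoic acid | CC(C)(CCCC(=O)O)Oc1cc(OCc2ccccc2)ccc1C=O
F6 | step 7 | 1-methoxy-3,5-bis{[2-(trimethylsilyl)ethoxy]methoxy}benzene | COc1cc(OCOCC[Si](C)(C)C)cc(OCOCC[Si](C)(C)C)c1
F7 | step 7 | (4-methoxy-2,6-bis{[2-(trimethylsilyl)ethoxy]methoxy}phenyl)lithium | COc1cc(OCOCC[Si](C)(C)C)c([Li])c(OCOCC[Si](C)(C)C)c1
F8 | step 7 | 4-(benzyloxy)-2-{[6-(4-methoxy-2,6-bis{[2-(trimethylsilyl)ethoxy]methoxy}phenyl)-2-methyl-6-oxohexan-2-yl]oxy}benzoic acid | COc1cc(OCOCC[Si](C)(C)C)c(C(=O)CCCC(C)(C)Oc2cc(OCc3ccccc3)ccc2C(=O)O)c(OCOCC[Si](C)(C)C)c1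
F9 | step 6 | 4-(benzyloxy)-2-[(2-methyl-6-oxohexan-2-yl)oxy]benzoic acid | O=CCCCC(C)(C)Oc1cc(OCc2ccccc2)ccc1C(=O)O
F10 | step 6 | 4-(benzyloxy)-2-({6-hydroxy-6-[4-methoxy-2,6-bis(methoxymethoxy)phenyl]-2-methylhexan-2-yl}oxy)benzoic acid (racemic) | COCOc1cc(OC)cc(OCOC)c1C(O)CCCC(C)(C)Oc1cc(OCc2ccccc2)ccc1C(=O)O
A1 | alternative 1 | 5,4'-bis(benzyloxy)-2'-fluoro-3-(3-hydroxy-3-methylbutyl)-7-methoxyflavone | COc1cc(OCc2ccccc2)c2c(=O)c(CCC(C)(C)O)c(oc2c1)-c1ccc(OCc2ccccc2)cc1F
A2 | alternative 1 | 2-(benzyloxy)-6-hydroxy-4-methoxybenzaldehyde | COc1cc(O)c(C=O)c(OCc2ccccc2)c1
A3 | alternative 1 | 6-[4-(benzyloxy)-2-fluorophenyl]-2-methylhex-5-yn-2-ol | CC(C)(O)CCC#Cc1ccc(OCc2ccccc2)cc1F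
A4 | alternative 2 | [9-(benzyloxy)-2,2-dimethyl-6-(pyrrolidin-1-yl)-2H-1-benzoxocin-5-yl][2,6-bis(benzyloxy)-4-methoxyphenyl]methanone | CC1(C)/C=C\C(C(=O)c2c(OCc3ccccc3)cc(OC)cc2OCc2ccccc2)=C(N2CCCC2)/c2ccc(OCc3ccccc3)cc2O1
A5 | alternative 2 | 1-[7-(benzyloxy)-2,2-dimethyl-2H-chromen-4-yl]pyrrolidine | CC1(C)C=C(N2CCCC2)c2ccc(OCc3ccccc3)cc2O1
A6 | alternative 2 | 1-[2,6-bis(benzyloxy)-4-methoxyphenyl]prop-2-yn-1-one | C#CC(=O)c1c(OCc2ccccc2)cc(OC)cc1OCc1ccccc1
A7 | alternative 3 | 4'-O-benzylcyclointegrin | COc1cc(O)c2c(=O)c3c(oc2c1)-c1ccc(OCc4ccccc4)cc1OC(C)(C)CC3
A8 | alternative 3 | 6-{2-[9-(benzyloxy)-6-methoxy-2,2-dimethyl-3,4-dihydro-2H-1-benzoxocin-5-yl]-2-oxoethyl}-4-methoxy-2H-pyran-2-one | COC1=C(C(=O)Cc2cc(OC)cc(=O)o2)CCC(C)(C)Oc2cc(OCc3ccccc3)ccc21
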